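How much product stands in the flask at 20 h, and which change lifts it most?

solid substrate 0.42 M; coupling partner 1.68 M; initiator 33 mM; time 20 h

- how much product there is at 20 h, in percent of the solid substrate charged
- the change that raises the amount of product at 20 h, in percent of the solid substrate charged most ("none" if none brings more than 2 percentage points) (Friday's / Sunday's / Saturday's / none)
- amount of product at 20 h, in percent of the solid substrate charged, after Sunday's

- Friday's: doubling the dissolution coefficient of step 7, all else as stated
- Sunday's: doubling the solubility in step 7, all else as stated
- Saturday's: doubling the amount of coupling partner, all else as stated

- percentages count the solid substrate that a species holds: one ended chains B counts as two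
- where a step has two of a species, its rate is k times that concentration squared, and two are used at each turn
- solid, in amounts per volume of the solution: solid substrate
- at the start none of the solid substrate is in solution
- run time (flask): 20 h

    initiator → 2 initiating radical (k1 = 0.00103 /h)
    starting material + initiating radical → capped initiator + first chain carrier (k2 = 23200 /M/s)
    coupling partner + first chain carrier → product + second chain carrier (k3 = 2.28 × 10⁵ /M/h)
    starting material + second chain carrier → released group + first chain carrier (k4 = 3.06 × 10⁶ /M/h)
    2 second chain carrier → ended chains A (k5 = 1.1 × 10⁶ /M/s)
    2 first chain carrier → ended chains B (k6 = 3 × 10⁶ /M/s)
    solid substrate ⇌ starting material, rate k7*(cs7 - [starting material]) while solid is left; crystals form when [starting material] > cs7 (cs7 = 0.30 M, k7 = 0.0361 /h)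

The hunch points to the coupling partner, but this reply starts from the solid. The zero of the scale is a solution kept empty: the solid then dissolves at full rate and gives 51.6% of its charge by the end. This delivery, dissolution coefficient times solubility times time over the charge, is the supply ceiling.

If pairs of second chain carrier end the chains and initiation balances those endings, starting material falls pseudo-first-order:

consumption constant = k4 × √(k1 [initiator] / k5) = 0.283 /h

This exceeds the dissolution coefficient, so the estimate puts [starting material] at 0.0339 M after a lag of 3.13 h, and gives the chain a share of 88.7% of the delivery:

product = ceiling × share × (1 − lag / time) = 38.6%

The coupling partner is absent from this form, its step running at 3.83 × 10⁵ /h against 1.04 × 10⁵ /h for the other propagation step. The form therefore favours Sunday's. For Sunday's the same form, with endings through the first chain carrier left out of it, gives an upper figure, 77.2%.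

The forecast gives 36.9%, below the figure above, names Sunday's, and puts 64% after that change. On Saturday's it says: “since dissolution limits the rate”.

The simulation gives 37.3% and Sunday's, with gains of 27 percentage points, 23 points for Friday's and 1 point for Saturday's, and 64.1% after Sunday's.

The flask's 37.3% is 72.3% of its ceiling. Read at 8.0 h, the same flask has a ceiling of 20.6%, and the same share and lag make 11.1% of product. The run of that flask at 8.0 h reads 11.3% of product, with 7.78% standing as starting material.

The numbers of this flask were set for the occasion; what happens was integrated by code.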